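**Strategy.** The route rests on cutting the C3–C4 bond of ring A. The C3 carbinol sits beside quaternary C4, and C4 bears the oxygenated carbon C18; taken to the aldehyde level and masked as an enol silyl ether, C18 makes C4 a nucleophile for a C3 aldehyde. The C5 stereocentre (H, C6, branched C4) is the one bought with (S)-carvone. A BF3-promoted intramolecular Mukaiyama aldol addition closes ring A in one operation, making C3–C4, the C3 carbinol and quaternary C4 (methyl axial, C18 equatorial). The precursor is a carvone-derived ring B enone with a C10 propanal arm trans to the C5-bound enol ether; ring B is completed by enone transposition, Claisen rearrangement at C9 and lactonisation onto C8.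

Key step: step 8

Remark on numbering: labdane numbers are used throughout (ring A: C1–C5 and C10; ring B: C5–C10; the carvone carbonyl is C9).

Assumption: soft enolisation of the hindered C18 aldehyde should give mainly the E enol silyl ether (silyloxy cis to the C4 methyl), and through an open transition state this geometry should place the C3 oxygen axial; the C3 configuration formed in step 8 is therefore not relied on and is re-set in steps 9 and 10, while C4 is expected to come out the same from either enol ether geometry.

Step 1
Reactants: 1 (S)-(+)-carvone; 2 iodomethane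
Product: 4 6-methylcarvone (C10 epimer mixture), via lithium dienolate 3 (not isolated)
Conditions: LiN(i-Pr)2, THF, −78 °C; then MeI, −78 → 0 °C
Reagents that add atoms: iodomethane, CI
Why: Kinetic deprotonation at the α′-methylene (C10) gives the cross-conjugated dienolate, which is C-methylated (enolate alkylation); both epimers give the same enolate in step 2, so the new centre need not be controlled.

Step 2
Reactants: 4 6-methylcarvone; 5 allyl bromide
Product: 7 6-allyl-6-methylcarvone (allyl trans to isopropenyl), via lithium enolate 6 (not isolated)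
Conditions: LiN(i-Pr)2, THF, −78 °C; then allyl bromide, DMPU, −78 → −20 °C
Reagents that add atoms: allyl bromide, C=CCBr
Why: Enolate alkylation in which the allyl halide approaches the tetrasubstituted enolate anti to the isopropenyl group on C5, setting quaternary C10 with the future C1–C3 arm trans to the C5 substituent.

Step 3
Reactants: 7 6-allyl-6-methylcarvone
Product: 8 isopropenyl epoxide (C4 epimer mixture)
Conditions: mCPBA (1.05 equiv), NaHCO3, CH2Cl2, 0 °C
Reagents that add atoms: mCPBA, OOC(=O)c1cccc(Cl)c1
Why: Prilezhaev epoxidation, in which the electron-rich 1,1-disubstituted alkene reacts faster than the monosubstituted allyl alkene and the electron-poor enone; the C4 centre is erased in step 5.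

Step 4
Reactants: 8 isopropenyl epoxide
Product: 9 C18 aldehyde (C4 epimer mixture)
Conditions: BF3·OEt2 (0.2 equiv), CH2Cl2, −78 → −40 °C
Reagents that add atoms: none
Why: Meinwald rearrangement, in which Lewis acid opening at tertiary C4 is followed by a 1,2-hydride shift from C18 to give the aldehyde.

Step 5
Reactants: 9 C18 aldehyde
Product: 10 (E)-C18 tert-butyldimethylsilyl enol ether
Conditions: TBSOTf (1.2 equiv), Et3N, CH2Cl2, −78 → 0 °C
Reagents that add atoms: tert-butyldimethylsilyl trifluoromethanesulfonate, CC(C)(C)[Si](C)(C)OS(=O)(=O)C(F)(F)F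
Why: Soft enolisation (O-silylation, then deprotonation at C4) is selective for the aldehyde because the enone has no α-hydrogen, and the E isomer should predominate because it keeps the bulky C5 ring carbon trans to oxygen.

Step 6
Reactants: 10 (E)-C18 silyl enol ether
Product: 12 C3,C9-diol (C9 epimer mixture), via 9-BBN adduct 11 (not isolated)
Conditions: 9-BBN (3 equiv), THF, 0 °C → rt; then 30% H2O2, pH 7 phosphate buffer, MeOH, 0 °C
Reagents that add atoms: hydrogen peroxide, OO
Why: Hydroboration–oxidation, in which 9-BBN adds anti-Markovnikov to the terminal alkene and deliberately reduces the conjugated ketone 1,2 (any unreduced ketone converges in step 7), while the trisubstituted enol ether and ring alkene are too hindered to react.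

Step 7
Reactants: 12 C3,C9-diol
Product: 13 key precursor (ring B enone, C10 propanal arm, (E)-C18 silyl enol ether)
Conditions: Pr4N[RuO4] (5 mol%), N-methylmorpholine N-oxide (4 equiv), 4 Å molecular sieves, CH2Cl2, rt
Reagents that add atoms: none
Why: Ley–Griffith oxidation turns the primary alcohol into the C3 aldehyde and the allylic carbinol back into the C9 enone in one neutral operation that should leave the silyl enol ether intact.

Step 8
Reactants: 13 key precursor
Product: 14 trans-fused bicyclic enone with C3 carbinol (axial), axial C4 methyl and equatorial C18 aldehyde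
Conditions: BF3·OEt2 (2.5 equiv), CH2Cl2 (0.005 M), −78 °C; aq. NaHCO3
Reagents that add atoms: none
Why: BF3 binds the C3 aldehyde, C4 of the C18 enol silyl ether attacks it through an open transition state, and the silyloxocarbenium ion loses silicon as the fluoride to leave the C18 aldehyde (intramolecular Mukaiyama aldol addition; closest known type: additions of aldehyde enol silyl ethers that create a quaternary carbon). Ring A closes in a 6-(enolexo)-exo-trig mode as a chair on the trans-diequatorial C10 and C5 arms of ring B. C4 is controlled by A(1,3) strain: the enol ether plane must stand perpendicular to the forming bond, and only the rotamer with C18 eclipsing C5–H keeps the C18 substituent syn to C5 away from the axial C10 methyl, so the C4 methyl ends axial and C18 equatorial. C3 is controlled by the enol ether geometry, because BF3 on the aldehyde oxygen avoids the silyloxy group: the E isomer should give the axial carbinol drawn and any Z isomer the equatorial one, and both converge in steps 9 and 10. The step needs the aldehyde to react in preference to the enone (C4 cannot reach the enone carbons without forming a four-membered ring) and ring closure to beat intermolecular addition, which the tether and high dilution secure.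

Step 9
Reactants: 14 β-hydroxy aldehyde
Product: 15 3-oxo-18-al enone
Conditions: Dess–Martin periodinane (1.5 equiv), NaHCO3, CH2Cl2, 0 °C → rt
Reagents that add atoms: none
Why: Dess–Martin oxidation of the secondary carbinol removes the C3 centre so that both carbinol epimers converge; the β-keto aldehyde cannot enolise between its carbonyl groups because C4 is quaternary.

Step 10
Reactants: 15 3-oxo-18-al enone
Product: 16 3,18-diol enone (C3 hydroxyl equatorial)
Conditions: Me4N[BH(OAc)3] (6 equiv), AcOH/MeCN (1:1), −20 °C → rt
Reagents that add atoms: none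
Why: Triacetoxyborohydride reduces the aldehyde but not the enone, and the C18 alkoxyborohydride then delivers hydride to the C3 ketone (Evans–Saksena hydroxyl-directed reduction) from the axial face, the other face being blocked by the axial C4 methyl, which sets the equatorial C3 carbinol.

Step 11
Reactants: 16 3,18-diol enone
Product: 17 3,18-O-isopropylidene enone
Conditions: 2,2-dimethoxypropane, PPTS (cat.), CH2Cl2, rt
Reagents that add atoms: 2,2-dimethoxypropane, COC(C)(C)OC
Why: Acid-catalysed transacetalisation closes the diequatorial 1,3-diol to a six-membered acetonide that masks both hydroxyls through the base, hydride and ylide steps.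

Step 12
Reactants: 17 acetonide enone
Product: 18 7,8-epoxy-9-ketone (epoxide on the face of C5–H)
Conditions: 30% H2O2, NaOH (aq., 0.5 equiv), MeOH, 0 °C → rt
Reagents that add atoms: hydrogen peroxide, OO
Why: Weitz–Scheffer epoxidation, in which hydroperoxide adds to C7 along the axial trajectory on the face of C5–H and opposite to the axial C10 methyl, setting C7 and C8 as carvone itself does.

Step 13
Reactants: 18 epoxy ketone
Product: 20 C7 allylic alcohol with C8=C9, via epoxy hydrazone 19 (not isolated)
Conditions: N2H4·H2O (5 equiv), AcOH (1 equiv), MeOH, 0 °C → rt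
Reagents that add atoms: none
Why: Wharton transposition, in which the epoxy hydrazone fragments with loss of N2 to the C8=C9 alkene and the C7 carbinol, whose configuration is inherited from the epoxide.

Step 14
Reactants: 20 C7 allylic alcohol; 21 N,N-dimethylacetamide dimethyl acetal
Product: 23 C9 N,N-dimethylacetamide with C7=C8, via ketene N,O-acetal 22 (not isolated)
Conditions: MeC(OMe)2NMe2 (5 equiv), xylene, 140 °C
Reagents that add atoms: N,N-dimethylacetamide dimethyl acetal, COC(C)(OC)N(C)C
Why: Eschenmoser–Claisen rearrangement, whose suprafacial [3,3] shift moves the two-carbon unit (C11, C12) from the pseudoaxial C7 oxygen to C9 on the same face, anti to the C10 methyl, setting C9 and moving the alkene to C7=C8.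

Step 15
Reactants: 23 C9 acetamide
Product: 25 7-iodo-8,12-lactone, via iminium ether iodide 24 (not isolated)
Conditions: I2 (3 equiv), MeCN, 0 °C → rt, dark; then THF/H2O
Reagents that add atoms: iodine, II; water, O
Why: Iodolactonisation of the γ,δ-unsaturated amide, in which the amide oxygen opens the iodonium ion at tertiary C8 in a 5-exo mode from the face of the C9 arm (only a cis-fused lactone is possible), iodine ends trans on C7 and water hydrolyses the iminium ether; this sets C8 with oxygen cis to the C9 chain.

Step 16
Reactants: 25 iodolactone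
Product: 26 8,12-lactone
Conditions: Bu3SnH (1.5 equiv), AIBN (cat.), toluene, 80 °C
Reagents that add atoms: none
Why: Radical chain dehalogenation removes the C7 iodine under neutral conditions that spare lactone and acetonide.

Step 17
Reactants: 26 lactone
Product: 27 8,12-lactol (anomer mixture)
Conditions: i-Bu2AlH (1.2 equiv), CH2Cl2, −78 °C; Rochelle salt work-up
Reagents that add atoms: none
Why: Partial reduction of the γ-lactone stops at the lactol because the tetrahedral aluminate is stable at low temperature.

Step 18
Reactants: 27 lactol; 28 (methoxymethyl)triphenylphosphonium chloride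
Product: 30 six-membered lactol (C13 hemiacetal on the C8 oxygen) with free 3,18-diol, via enol ether 29 (not isolated)
Conditions: Ph3P+CH2OMe Cl− (4 equiv), KN(SiMe3)2 (3.8 equiv), THF, 0 °C → rt; then 2 M HCl, THF, rt
Reagents that add atoms: (methoxymethyl)triphenylphosphonium chloride, COC[P+](c1ccccc1)(c1ccccc1)c1ccccc1.[Cl-]; water, O
Why: Wittig methoxymethylenation of the open hydroxy-aldehyde form adds C13, so that C12 remains a methylene; aqueous acid then hydrolyses the enol ether to the homologous aldehyde (held as the lactol) and cleaves the acetonide in the same operation.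

Step 19
Reactants: 30 six-membered lactol; 31 dimethyl (1-diazo-2-oxopropyl)phosphonate
Product: 32 terminal alkyne triol
Conditions: Ohira–Bestmann reagent (2 equiv), K2CO3 (3 equiv), MeOH, rt
Reagents that add atoms: dimethyl (1-diazo-2-oxopropyl)phosphonate, COP(=O)(OC)C(=[N+]=[N-])C(C)=O
Why: Seyferth–Gilbert homologation (Ohira–Bestmann variant) of the aldehyde in equilibrium with the lactol gives the C13≡C14 alkyne under mild base that tolerates the free hydroxyls.

Step 20
Reactants: 32 alkyne triol
Product: 33 C18 tert-butyldimethylsilyl ether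
Conditions: TBSCl (1.2 equiv), imidazole, DMF, 0 °C → rt
Reagents that add atoms: tert-butyldimethylsilyl chloride, CC(C)(C)[Si](C)(C)Cl
Why: Silylation selects the primary C18 hydroxyl over the hindered secondary C3 and tertiary C8 hydroxyls.

Step 21
Reactants: 33 C18 silyl ether; 34 acetic anhydride
Product: 35 C3 acetate C18 silyl ether
Conditions: Ac2O, pyridine, DMAP (cat.), CH2Cl2, rt
Reagents that add atoms: acetic anhydride, CC(=O)OC(C)=O
Why: Acylation takes the only accessible hydroxyl (C3), since the tertiary C8 hydroxyl does not acylate under these conditions.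

Step 22
Reactants: 35 C3 acetate C18 silyl ether
Product: 36 C3 acetate alkyne diol
Conditions: HF·pyridine, pyridine, THF, 0 °C → rt
Reagents that add atoms: none
Why: Fluoride cleavage of the primary silyl ether under buffered, slightly acidic conditions avoids 1,3-acyl migration from the C3 to the C18 oxygen.

Step 23
Reactants: 36 C3 acetate alkyne diol; 37 ethylene
Product: 38 target
Conditions: ethylene (1 atm), second-generation Grubbs catalyst RuCl2(H2IMes)(PCy3)(=CHPh) (10 mol%), toluene, 80 °C
Reagents that add atoms: ethylene, C=C
Why: Enyne cross-metathesis of the terminal alkyne with ethylene forms the 2-substituted buta-1,3-diene (C13=C16, C14=C15) directly and touches no stereocentre.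

**Compound list**

1 | (S)-(+)-carvone | CC1=CC[C@H](C(C)=C)CC1=O | starting material
2 | iodomethane | CI | starting material
3 | lithium dienolate of carvone (not isolated) | CC1=CC[C@H](C(C)=C)C=C1O[Li] | intermediate
4 | 6-methylcarvone (C10 epimer mixture) | CC1=CC[C@H](C(C)=C)C(C)C1=O | intermediate
5 | allyl bromide | C=CCBr | starting material
6 | lithium enolate of 6-methylcarvone (not isolated) | CC1=CC[C@H](C(C)=C)C(C)=C1O[Li] | intermediate
7 | 6-allyl-6-methylcarvone; allyl on C10 trans to isopropenyl on C5, methyl cis | C=CC[C@]1(C)[C@@H](C(C)=C)CC=C(C)C1=O | intermediate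
8 | epoxide of the isopropenyl group of 7 (C4 epimer mixture) | C=CC[C@]1(C)[C@@H](C2(C)CO2)CC=C(C)C1=O | intermediate
9 | C18 aldehyde (C4 epimer mixture) | C=CC[C@]1(C)[C@@H](C(C)C=O)CC=C(C)C1=O | intermediate
10 | (E)-C18 tert-butyldimethylsilyl enol ether (silyloxy cis to the C4 methyl) | C=CC[C@]1(C)[C@@H](/C(C)=C/O[Si](C)(C)C(C)(C)C)CC=C(C)C1=O | intermediate
11 | 9-BBN adduct: C3 B-alkyl borane and C9 O-borinate (not isolated) | B1(CCC[C@]2(C)[C@@H](/C(C)=C/O[Si](C)(C)C(C)(C)C)CC=C(C)C2OB3C4CCCC3CCC4)C5CCCC1CCC5 | intermediate
12 | C3,C9-diol with (E)-silyl enol ether (C9 epimer mixture) | OCCC[C@]1(C)[C@@H](/C(C)=C/O[Si](C)(C)C(C)(C)C)CC=C(C)C1O | intermediate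
13 | key precursor: ring B enone, C10 propanal arm trans to the C5-bound (E)-C18 silyl enol ether | O=CCC[C@]1(C)[C@@H](/C(C)=C/O[Si](C)(C)C(C)(C)C)CC=C(C)C1=O | intermediate
14 | key product: trans-fused bicyclic enone, C3 carbinol axial, C4 methyl axial, C18 aldehyde equatorial | O=C1[C@]2(C)CC[C@H](O)[C@](C)(C=O)[C@H]2CC=C1C | intermediate
15 | 3-oxo-18-al enone | O=C1[C@]2(C)CCC(=O)[C@](C)(C=O)[C@H]2CC=C1C | intermediate
16 | 3,18-diol enone, C3 hydroxyl equatorial | O=C1[C@]2(C)CC[C@@H](O)[C@](C)(CO)[C@H]2CC=C1C | intermediate
17 | 3,18-O-isopropylidene enone | O=C1[C@]2(C)CC[C@H]3OC(C)(C)OC[C@]3(C)[C@H]2CC=C1C | intermediate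
18 | 7,8-epoxy-9-ketone, epoxide on the face of C5–H | O=C1[C@]2(C)CC[C@H]3OC(C)(C)OC[C@]3(C)[C@H]2C[C@@H]4O[C@]14C | intermediate
19 | epoxy hydrazone (not isolated) | NN=C1[C@]2(C)CC[C@H]3OC(C)(C)OC[C@]3(C)[C@H]2C[C@@H]4O[C@]14C | intermediate
20 | C7 allylic alcohol with C8=C9, hydroxyl anti to the C10 methyl | CC1=C[C@]2(C)CC[C@H]3OC(C)(C)OC[C@]3(C)[C@H]2C[C@@H]1O | intermediate
21 | N,N-dimethylacetamide dimethyl acetal | COC(C)(OC)N(C)C | starting material
22 | ketene N,O-acetal of 20 (not isolated) | CC1=C[C@]2(C)CC[C@H]3OC(C)(C)OC[C@]3(C)[C@H]2C[C@@H]1OC(=C)N(C)C | intermediate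
23 | C9 N,N-dimethylacetamide with C7=C8, chain anti to the C10 methyl | CN(C)C(=O)C[C@@H]1[C@]2(C)CC[C@H]3OC(C)(C)OC[C@]3(C)[C@H]2CC=C1C | intermediate
24 | iminium ether iodide (not isolated) | C[N+](C)=C1C[C@@H]2[C@]3(C)CC[C@H]4OC(C)(C)OC[C@]4(C)[C@H]3C[C@@H](I)[C@]2(C)O1.[I-] | intermediate
25 | 7-iodo-8,12-lactone, cis-fused, iodine trans to the lactone oxygen | O=C1C[C@@H]2[C@]3(C)CC[C@H]4OC(C)(C)OC[C@]4(C)[C@H]3C[C@@H](I)[C@]2(C)O1 | intermediate
26 | 8,12-lactone | O=C1C[C@@H]2[C@]3(C)CC[C@H]4OC(C)(C)OC[C@]4(C)[C@H]3CC[C@]2(C)O1 | intermediate
27 | 8,12-lactol (anomer mixture) | OC1C[C@@H]2[C@]3(C)CC[C@H]4OC(C)(C)OC[C@]4(C)[C@H]3CC[C@]2(C)O1 | intermediate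
28 | (methoxymethyl)triphenylphosphonium chloride | COC[P+](c1ccccc1)(c1ccccc1)c1ccccc1.[Cl-] | starting material
29 | methyl enol ether with free C8 hydroxyl (E/Z mixture, not isolated) | COC=CC[C@@H]1[C@]2(C)CC[C@H]3OC(C)(C)OC[C@]3(C)[C@H]2CC[C@]1(C)O | intermediate
30 | six-membered lactol (C13 hemiacetal on the C8 oxygen) with free 3,18-diol (anomer mixture) | OC1CC[C@@H]2[C@]3(C)CC[C@@H](O)[C@](C)(CO)[C@H]3CC[C@]2(C)O1 | intermediate
31 | dimethyl (1-diazo-2-oxopropyl)phosphonate | COP(=O)(OC)C(=[N+]=[N-])C(C)=O | starting material
32 | terminal alkyne 3,8,18-triol | C#CCC[C@@H]1[C@]2(C)CC[C@@H](O)[C@](C)(CO)[C@H]2CC[C@]1(C)O | intermediate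
33 | C18 tert-butyldimethylsilyl ether | C#CCC[C@@H]1[C@]2(C)CC[C@@H](O)[C@](C)(CO[Si](C)(C)C(C)(C)C)[C@H]2CC[C@]1(C)O | intermediate
34 | acetic anhydride | CC(=O)OC(C)=O | starting material
35 | C3 acetate C18 silyl ether | C#CCC[C@@H]1[C@]2(C)CC[C@@H](OC(C)=O)[C@](C)(CO[Si](C)(C)C(C)(C)C)[C@H]2CC[C@]1(C)O | intermediate
36 | C3 acetate alkyne 8,18-diol | C#CCC[C@@H]1[C@]2(C)CC[C@@H](OC(C)=O)[C@](C)(CO)[C@H]2CC[C@]1(C)O | intermediate
37 | ethylene | C=C | starting material
38 | target, 3-acetoxy-labda-13(16),14-diene-8,18-diol stereoisomer | C=CC(=C)CC[C@@H]1[C@]2(C)CC[C@@H](OC(C)=O)[C@](C)(CO)[C@H]2CC[C@]1(C)O | target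

**Total step count:** 23. **Longest linear sequence:** 23 steps from (S)-carvone.

**Steps most likely to fail**

1. Step 8. The open transition state may not discriminate the two rotamers about C5–C4 well enough (erosion of facial selectivity at C4), or the enol ether may be cleaved before it cyclises. The fallback sets out from 7 and returns at 16; it forms C3–C4 by an intramolecular nitrile oxide cycloaddition onto the untouched isopropenyl group instead. Dicyclohexylborane (c-Hex2BH) hydroborates the monosubstituted allyl alkene of 7 selectively, and buffered H2O2 gives the keto alcohol F1. Dess–Martin oxidation gives the keto aldehyde F2 and re-oxidises any C9 carbinol. NH2OH·HCl and NaOAc give the aldoxime F3. NaOCl generates the nitrile oxide, which adds to the isopropenyl alkene to close ring A as the isoxazoline F4; the five-membered ring holds the oxygen-bearing carbon (future C18) equatorial and so forces the C4 methyl axial. Mo(CO)6 in wet MeCN cleaves the N–O bond and hydrolyses the imine to the hydroxy ketone F5, which the conditions of step 10 reduce to 16.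

2. Step 13. Hydrazone formation at the C9 ketone, flanked by quaternary C10 and the epoxide carbon C8, may be slow enough for nucleophilic epoxide opening to compete. The fallback sets out from 18 and returns at 20, replacing hydrazone fragmentation by radical fragmentation. NaBH4 in MeOH reduces 18 to the epoxy alcohol F6. NaH, CS2 and MeI give the xanthate F7. Bu3SnH with AIBN generates the C9 radical, which opens the neighbouring epoxide by scission of C8–O to the C8=C9 alkene and the C7 alkoxyl radical; hydrogen transfer gives 20 with C7 unchanged.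

3. Step 15. The rigid trans-fused ring B forces the amide oxygen to open the iodonium ion along a diequatorial (twist-boat) trajectory, so cyclisation may be slow and iodohydrin formation or simple reversal may take over. The fallback sets out from 20 and returns at 26; it closes the lactone through the planar tertiary C8 cation, which has no anti-periplanar demand. Ac2O, pyridine and DMAP give the allylic acetate F8. Ireland–Claisen rearrangement (LiN(i-Pr)2, Me3SiCl, THF, −78 → 65 °C, aqueous work-up) gives the C9 acetic acid F9 with the same facial outcome as step 14. TsOH·H2O in toluene at 80 °C protonates C7, the carboxyl group captures the C8 cation from the only face it can reach, and the acetonide is lost, giving the diol lactone F10. The conditions of step 11 restore the acetonide and give 26.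

**Further compounds**

F1 | step 8 | keto alcohol: 7 with the allyl group hydroborated to the C3 primary alcohol, isopropenyl intact | OCCC[C@]1(C)[C@@H](C(C)=C)CC=C(C)C1=O
F2 | step 8 | keto aldehyde with intact isopropenyl group | O=CCC[C@]1(C)[C@@H](C(C)=C)CC=C(C)C1=O
F3 | step 8 | C3 aldoxime | ON=CCC[C@]1(C)[C@@H](C(C)=C)CC=C(C)C1=O
F4 | step 8 | ring A isoxazoline (C3=N, O on the equatorial CH2 of C4, C4 methyl axial) | O=C1[C@]2(C)CCC3=NOC[C@]3(C)[C@H]2CC=C1C
F5 | step 8 | 3-oxo-18-hydroxy enone | O=C1[C@]2(C)CCC(=O)[C@](C)(CO)[C@H]2CC=C1C
F6 | step 13 | 7,8-epoxy-9-ol (C9 epimer mixture) | OC1[C@]2(C)CC[C@H]3OC(C)(C)OC[C@]3(C)[C@H]2C[C@@H]4O[C@]14C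
F7 | step 13 | C9 S-methyl xanthate of F6 | CSC(=S)OC1[C@]2(C)CC[C@H]3OC(C)(C)OC[C@]3(C)[C@H]2C[C@@H]4O[C@]14C
F8 | step 15 | C7 allylic acetate of 20 | CC1=C[C@]2(C)CC[C@H]3OC(C)(C)OC[C@]3(C)[C@H]2C[C@@H]1OC(C)=O
F9 | step 15 | C9 acetic acid with C7=C8 | OC(=O)C[C@@H]1[C@]2(C)CC[C@H]3OC(C)(C)OC[C@]3(C)[C@H]2CC=C1C
F10 | step 15 | 8,12-lactone 3,18-diol | O=C1C[C@@H]2[C@]3(C)CC[C@@H](O)[C@](C)(CO)[C@H]3CC[C@]2(C)O1
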